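## Analysis of the target

The target 21 is an isoflavone: benzene ring A is fused to pyranone ring C, and C3 carries a 4-hydroxyphenyl group (ring B). Ring A is of the phloroglucinol type, with free hydroxyls on C5 and C7, the ring oxygen O1 on C8a, and an (E)-4-hydroxy-3-methylbut-2-enyl chain on C6. There is no stereocentre. The only stereochemical element is the trisubstituted side-chain alkene, in which the hydroxymethyl group is trans to the benzylic methylene.

The sensitive groups are the three phenols, the primary allylic alcohol and the electron-rich alkene, which lies between two phenols and can cyclise onto either under strong acid. Ring C opens at C2 under hydroxide or alkoxide.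

The main difficulty is regiochemical. C6 and C8 are both flanked by two oxygens, so alkylation of a finished 5,7-dihydroxyisoflavone cannot tell them apart. The allylic oxygen must also be introduced with E geometry in a molecule that tolerates neither strong acid nor strong base.

The strategy rests on one structural feature: C8a (bearing O1) and C4a (bearing the C4 carbonyl) are adjacent carbons of ring A, and C4a is flanked by the C5 oxygen. An aryne spanning C8a–C4a can take up both substituents in one operation, with the C5 oxygen deciding which goes where. The aryne can be made from a phenol that is symmetric about the axis through C6 and C8a, so the chain is fixed at C6 before ring C exists.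

## Retrosynthetic reasoning

**21 to 20.** The three aryl O–CH2 acetal bonds are cut last. The phenols then stay masked through every basic, organometallic and oxidative step, and the final operation is a mild acid treatment that only has to spare the allylic alcohol and the alkene.

**20 to 19.** The C–O bond at the terminal allylic carbon of the chain is cut next, so the chain travels through the route as a plain prenyl group. An allylic ester would not survive the alkyllithium used to build the aryne precursor, and its removal at the end would need alkoxide, which opens ring C at C2. An allylic acetal or silyl ether would have to pass a triflating agent and hot fluoride. The oxidation cannot come earlier than 19 either, because the active methylene of deoxybenzoin 16 is itself open to selenium-based oxidation. The forward step must oxidise only the methyl group trans to the chain and leave the doubly activated C1' methylene and the pyranone alone.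

**19 to 16 and 17.** The O1–C2 and C2–C3 bonds are cut, removing the single carbon C2 as amide acetal 17. This leaves 2-hydroxydeoxybenzoin 16, whose one free phenol is the only oxygen that can close ring C. The forward step is condensation at the active methylene followed by addition–elimination by that phenol.

**16 to 11 and 14 (through aryne 15).** The O1–C8a and C4–C4a bonds are cut together. A Friedel–Crafts or Hoesch acylation would make only the C4–C4a bond and would leave one phenol to be freed selectively afterwards. The aryne disconnection makes both bonds at adjacent carbons, at positions fixed by where silicon and triflate sit, and releases exactly one phenol. The forward step must place oxygen on the aryne carbon remote from the flanking acetal oxygen, and the acyl shift must outrun protonation of the aryl anion.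

**14 to 12.** The aryl O–CH2 acetal bond is cut, so the ring-B unit comes from phenolic acid 12.

**11 to 8 (through 9 and 10).** The C–Si bond at C2 and the O–S bond of the triflate are cut. Silicon is delivered from oxygen to the ortho carbon after halogen–metal exchange, so the bromine of 8 fixes its position.

**8 to 7.** The C–Br bond is cut. Phenol 7 has a mirror axis through C1 and C4, so its two free ring positions are the same. Halogenation has no regiochemical choice, and this is where 6- versus 8-substitution of the final isoflavone is settled.

**7 to 6, then to 3 and 4.** The O–Si bond is cut, then the aryl–CH2 bond of the chain. The forward reaction is lithiation at the one carbon lying between two chelating acetal oxygens (aryllithium 5), then allylation with prenyl bromide 4 at its primary carbon.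

**3 to 2 to 1.** The two acetal O–C bonds and the O–Si bond are cut, back to phloroglucinol 1. The forward steps set one oxygen (the future O1) apart from the other two (the future C5 and C7 oxygens) with a bulky silyl group that neither directs metalation nor migrates.

## Alternatives that were turned down

**Alternative 1:** The disconnection is the C2=C3 double bond of ring C. In the forward direction, diene A2 (an aryl vinyl ether that also carries a 1,1-disubstituted 2-aryl enone) would be closed by a second-generation Hoveyda–Grubbs catalyst to the protected isoflavone A1, expelling the two terminal methylene groups as a gaseous C2 olefin.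

- For it: the closure is catalytic, neutral and runs near room temperature. On mildness it is stronger than the 125 °C fluoride step chosen here, and its regiochemistry within ring C is unambiguous.
- Against it: A1 has no C6 chain. The chain would have to be attached to a finished 5,7-dioxygenated isoflavone, where C6 and C8 are both flanked by two oxygens and ring C is electrophilic at C2 towards the organometallics that directed metalation needs.
- Against it: the enol ether terminus of A2 gives a stabilised, slowly turning-over carbene, and the aryl enone terminus is hindered and prone to polymerise.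
- Against it: A2 still needs the ring A–C4 bond, so the acylation problem is moved, not solved. Ring C then costs a methylenation, an O-vinylation of a hindered hydrogen-bonded phenol and the metathesis, against one condensation with 17 in the chosen route.
- In its place the chosen strategy offers a substitution pattern fixed by symmetry before ring C is formed.

**Alternative 2:** The disconnection is the C3–C4 bond. In the forward direction, aldehyde A4 (an aryl phenacyl ether) would be treated with a triazolium-derived N-heterocyclic carbene and an amine base. The acyl-anion equivalent formed at the aldehyde carbon would add to the tethered ketone (6-exo-trig) to give the racemic 3-hydroxyisoflavanone A3, which must then be dehydrated across C2–C3.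

- For it: the closure is organocatalytic and mild, and the chain is already in place. If A4 were made by ortho-formylation of a symmetric phenol of the type of 7, its regiochemistry would be as secure as in the chosen route, so on that point it is equally strong.
- Against it: a stereocentre is made at C3 only to be destroyed. The dehydration concerns a hindered tertiary hydroxyl next to a carbonyl, where ionisation is disfavoured and activation must be carried out beside three acetals and an allylic silyl ether.
- Against it: the aldehyde is flanked by two oxygens and is a poor electrophile towards the carbene.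
- Against it: the phenacyl methylene is acidic, so the amine base can divert A4 by intramolecular aldol condensation onto the aldehyde to an aroylbenzofuran.
- Against it: the allylic oxygen has to be carried protected throughout.
- In its place the chosen strategy offers the isoflavone oxidation level directly after the one-carbon condensation, with no redox or elimination step and no stereocentre.

**Alternative 3:** The disconnection is the C4a–C5 bond, so ring A itself is built from an open chain. In the forward direction, triketo ester A6 would be cyclised with alkoxide base. The methylene between the two ketones nearest the aryl end attacks the ester carbonyl (Claisen condensation), and enolisation gives the trihydroxydeoxybenzoin A5.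

- For it: the step is biomimetic, needs no directing or blocking groups on an arene, and places the acyl group unambiguously. On conceptual economy of ring A it is stronger.
- Against it: ring A is available as 1, so building it spends steps where none are needed.
- Against it: A6 needs polyanion chemistry and can cyclise in other modes, by aldol closure to a resorcylate-type ring or by lactonisation to a pyranone.
- Against it: A5 has three free phenols and no chain. After C-alkylation (which competes with O- and poly-alkylation), either ortho hydroxyl can close ring C, so 6- and 8-substituted isoflavones both arise.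
- In its place the chosen strategy offers the regiochemistry settled by the symmetry of 7 and by the single phenol released in the key step.

Key step: step 8

Remark on the chemistry: commercial phloroglucinol is taken as the anhydrous solid (the dihydrate is dried before use).

## Route

Step 1
Reactants: 1 phloroglucinol (benzene-1,3,5-triol)
Product: 2 5-{[tri(propan-2-yl)silyl]oxy}benzene-1,3-diol
Conditions: 1 (3 equiv), i-Pr3SiCl (1 equiv), imidazole (1.5 equiv), DMF, 0 °C → rt
Reagents that add atoms: chlorotri(propan-2-yl)silane CC(C)[Si](Cl)(C(C)C)C(C)C
Why: Silyl ether formation at one of three equivalent phenols; with the cheap triol in threefold excess the silyl chloride should be consumed mainly as the mono-ether, and unreacted 1 is washed out with water while any bis-silyl ether is far less polar. The bulky group is chosen because it resists n-BuLi and does not direct metalation.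

Step 2
Reactants: 2 5-{[tri(propan-2-yl)silyl]oxy}benzene-1,3-diol
Product: 3 [3,5-bis(methoxymethoxy)phenoxy]tri(propan-2-yl)silane
Conditions: MOMCl (2.6 equiv), i-Pr2NEt (3 equiv), CH2Cl2, 0 °C → rt
Reagents that add atoms: chloromethyl methyl ether COCCl
Why: Base-mediated O-alkylation (acetal formation) of both remaining phenols; the hindered aryl silyl ether is inert to the amine base, and the symmetric product has two chelating acetal oxygens flanking C4.

Step 3
Reactants: 3 [3,5-bis(methoxymethoxy)phenoxy]tri(propan-2-yl)silane; 4 prenyl bromide (1-bromo-3-methylbut-2-ene)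
Product: 6 [3,5-bis(methoxymethoxy)-4-(3-methylbut-2-en-1-yl)phenoxy]tri(propan-2-yl)silane, via aryllithium 5 (not isolated)
Conditions: n-BuLi (1.15 equiv), THF, 0 °C; CuI (0.1 equiv), then 4 (1.3 equiv), –78 °C → rt
Reagents that add atoms: none
Why: Directed ortho-metalation: the carbon between the two methoxymethoxy groups is deprotonated because both acetal oxygens chelate lithium, while the positions next to the bulky, poorly coordinating silyl ether are not activated. Copper-catalysed allylic substitution at the primary carbon of 4 (SN2, not SN2') should then give the linear prenyl arene.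

Step 4
Reactants: 6 [3,5-bis(methoxymethoxy)-4-(3-methylbut-2-en-1-yl)phenoxy]tri(propan-2-yl)silane
Product: 7 3,5-bis(methoxymethoxy)-4-(3-methylbut-2-en-1-yl)phenol
Conditions: Bu4NF (1.1 equiv), AcOH (1.1 equiv), THF, 0 °C → rt
Reagents that add atoms: none
Why: Fluoride-induced cleavage of the aryl silyl ether, driven by the Si–F bond and the good phenoxide leaving group; acetic acid buffers the electron-rich phenoxide, and the acetals and the alkene are not touched.

Step 5
Reactants: 7 3,5-bis(methoxymethoxy)-4-(3-methylbut-2-en-1-yl)phenol
Product: 8 2-bromo-3,5-bis(methoxymethoxy)-4-(3-methylbut-2-en-1-yl)phenol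
Conditions: NBS (1.0 equiv), MeCN, –30 °C, dark
Reagents that add atoms: N-bromosuccinimide O=C1CCC(=O)N1Br
Why: Electrophilic aromatic bromination ortho to the free hydroxyl; 7 has a mirror axis through C1 and C4, so its two free ring positions are equivalent and only one monobromide can form. In an aprotic medium at low temperature the highly activated phenol ring should react far faster than the trisubstituted alkene, and one equivalent of reagent limits dibromination.

Step 6
Reactants: 8 2-bromo-3,5-bis(methoxymethoxy)-4-(3-methylbut-2-en-1-yl)phenol
Product: 11 3,5-bis(methoxymethoxy)-4-(3-methylbut-2-en-1-yl)-2-(trimethylsilyl)phenyl trifluoromethanesulfonate, via aryl trimethylsilyl ether 9 (not isolated), via lithium silylphenolate 10 (not isolated)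
Conditions: HMDS (1.5 equiv), THF, 65 °C, then evaporation; n-BuLi (1.1 equiv), THF, –78 °C; Tf2O (1.2 equiv), –78 °C
Reagents that add atoms: hexamethyldisilazane C[Si](C)(C)N[Si](C)(C)C; trifluoromethanesulfonic anhydride O=S(=O)(OS(=O)(=O)C(F)(F)F)C(F)(F)F
Why: O-silylation, then bromine–lithium exchange gives a fleeting ortho-lithiated aryl silyl ether that undergoes the anionic 1,3 O→C silyl shift (retro-Brook rearrangement) to phenolate 10, which is triflated on oxygen; this is the standard one-flask entry to 2-(trimethylsilyl)aryl triflates. Exchange at –78 °C is faster than attack on the acetals or on the benzylic/allylic methylene, and the phenolate should react with the anhydride before the acetals can be activated.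

Step 7
Reactants: 12 4-hydroxyphenylacetic acid
Product: 14 2-[4-(methoxymethoxy)phenyl]acetic acid, via methoxymethyl ester 13 (not isolated)
Conditions: MOMCl (2.5 equiv), i-Pr2NEt (3 equiv), CH2Cl2, 0 °C → rt; then LiOH (3 equiv), THF/MeOH/H2O, rt; 1 M HCl to pH 4, 0 °C
Reagents that add atoms: chloromethyl methyl ether COCCl; lithium hydroxide [Li+].[OH-]
Why: Exhaustive methoxymethylation gives ester-ether 13, whose acyl acetal ester is saponified under conditions that leave the aryl acetal intact. Acidification only to pH 4 in the cold keeps the acid-labile ether.

Step 8
Reactants: 11 3,5-bis(methoxymethoxy)-4-(3-methylbut-2-en-1-yl)-2-(trimethylsilyl)phenyl trifluoromethanesulfonate; 14 2-[4-(methoxymethoxy)phenyl]acetic acid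
Product: 16 1-[6-hydroxy-2,4-bis(methoxymethoxy)-3-(3-methylbut-2-en-1-yl)phenyl]-2-[4-(methoxymethoxy)phenyl]ethan-1-one, via aryne 15 (not isolated)
Conditions: 14 (1.2 equiv), CsF (4 equiv), THF, 125 °C, sealed tube
Reagents that add atoms: none
Why: Fluoride attacks silicon of 11 and triflate leaves, giving aryne 15; the cesium carboxylate of 14 adds through oxygen to the aryne carbon remote from the flanking methoxymethoxy group (future C8a), because that inductively withdrawing substituent distorts the triple bond towards attack at the distal carbon and stabilises the negative charge developing on the carbon next to it (future C4a). The aryl anion, now ortho to the new aryl ester, attacks the ester carbonyl (4-exo-trig) to give a benzoxete-type alkoxide, which opens to the ortho-acyl phenoxide, so O1–C8a and C4–C4a are formed in one operation. The closest known reaction type is the fluoride-induced insertion of arynes from 2-(trimethylsilyl)aryl triflates into the C–O bond of carboxylic acids to give ortho-hydroxyaryl ketones, which with 3-alkoxyarynes places the acyl group beside the alkoxy group. No ring persists and no stereocentre is formed. The step needs regioselectivity (oxygen at C8a, acyl at C4a), which the 3-methoxymethoxy group secures, and acyl transfer faster than protonation of the aryl anion, which the high temperature and the excess of CsF (acid held as carboxylate) should favour. The second acetal and the prenyl chain are remote from the triple bond and only lock the pattern, so the single phenol released is the future O1.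

Step 9
Reactants: 16 1-[6-hydroxy-2,4-bis(methoxymethoxy)-3-(3-methylbut-2-en-1-yl)phenyl]-2-[4-(methoxymethoxy)phenyl]ethan-1-one; 17 N,N-dimethylformamide dimethyl acetal
Product: 19 5,7-bis(methoxymethoxy)-3-[4-(methoxymethoxy)phenyl]-6-(3-methylbut-2-en-1-yl)-4H-chromen-4-one, via enaminone 18 (not isolated)
Conditions: 17 (4 equiv), toluene, 90 °C
Reagents that add atoms: none
Why: Condensation of the amide acetal with the active methylene gives enaminone 18; the only free phenol then adds to the enamine carbon in a 6-endo-trig addition–elimination with loss of dimethylamine, closing the pyranone (deoxybenzoin route to isoflavones). Because the other two ring-A oxygens are protected, closure can only go through the oxygen placed in step 8, which puts the chain at C6.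

Step 10
Reactants: 19 5,7-bis(methoxymethoxy)-3-[4-(methoxymethoxy)phenyl]-6-(3-methylbut-2-en-1-yl)-4H-chromen-4-one
Product: 20 6-[(2E)-4-hydroxy-3-methylbut-2-en-1-yl]-5,7-bis(methoxymethoxy)-3-[4-(methoxymethoxy)phenyl]-4H-chromen-4-one
Conditions: SeO2 (0.5 equiv), t-BuOOH (3 equiv, in decane), CH2Cl2, 0 °C → rt
Reagents that add atoms: selenium dioxide O=[Se]=O; tert-butyl hydroperoxide CC(C)(C)OO
Why: Selenium dioxide allylic oxidation with the hydroperoxide as terminal oxidant: an ene reaction at the more substituted alkene terminus followed by a [2,3]-sigmatropic shift oxidises the methyl group trans to the chain, which sets the E geometry of the allylic alcohol. The C1' methylene sits on the less substituted terminus and should not be attacked, and the pyranone and acetals are inert; the step is placed after ring closure because the active methylene of 16 would itself be oxidised.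

Step 11
Reactants: 20 6-[(2E)-4-hydroxy-3-methylbut-2-en-1-yl]-5,7-bis(methoxymethoxy)-3-[4-(methoxymethoxy)phenyl]-4H-chromen-4-one
Product: 21 5,7-dihydroxy-6-[(2E)-4-hydroxy-3-methylbut-2-en-1-yl]-3-(4-hydroxyphenyl)-4H-chromen-4-one
Conditions: 3 M aq. HCl/MeOH (1:5), 45 °C
Reagents that add atoms: none
Why: Acid-catalysed transacetalisation to methanol removes the three aryl methoxymethyl groups; aryl acetals cleave under conditions mild enough that the primary allylic alcohol should not ionise and the alkene should not be protonated. The E geometry is not affected.

## Compound list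

1 | phloroglucinol (benzene-1,3,5-triol) | Oc1cc(O)cc(O)c1 | starting material
2 | 5-{[tri(propan-2-yl)silyl]oxy}benzene-1,3-diol | CC(C)[Si](Oc1cc(O)cc(O)c1)(C(C)C)C(C)C | intermediate
3 | [3,5-bis(methoxymethoxy)phenoxy]tri(propan-2-yl)silane | COCOc1cc(OCOC)cc(O[Si](C(C)C)(C(C)C)C(C)C)c1 | intermediate
4 | prenyl bromide (1-bromo-3-methylbut-2-ene) | CC(C)=CCBr | starting material
5 | [2,6-bis(methoxymethoxy)-4-{[tri(propan-2-yl)silyl]oxy}phenyl]lithium | [Li]c1c(OCOC)cc(O[Si](C(C)C)(C(C)C)C(C)C)cc1OCOC | intermediate (not isolated)
6 | [3,5-bis(methoxymethoxy)-4-(3-methylbut-2-en-1-yl)phenoxy]tri(propan-2-yl)silane | COCOc1cc(O[Si](C(C)C)(C(C)C)C(C)C)cc(OCOC)c1CC=C(C)C | intermediate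
7 | 3,5-bis(methoxymethoxy)-4-(3-methylbut-2-en-1-yl)phenol | COCOc1cc(O)cc(OCOC)c1CC=C(C)C | intermediate
8 | 2-bromo-3,5-bis(methoxymethoxy)-4-(3-methylbut-2-en-1-yl)phenol | COCOc1cc(O)c(Br)c(OCOC)c1CC=C(C)C | intermediate
9 | [2-bromo-3,5-bis(methoxymethoxy)-4-(3-methylbut-2-en-1-yl)phenoxy]trimethylsilane | COCOc1cc(O[Si](C)(C)C)c(Br)c(OCOC)c1CC=C(C)C | intermediate (not isolated)
10 | lithium 3,5-bis(methoxymethoxy)-4-(3-methylbut-2-en-1-yl)-2-(trimethylsilyl)phenolate | [Li+].COCOc1cc([O-])c([Si](C)(C)C)c(OCOC)c1CC=C(C)C | intermediate (not isolated)
11 | 3,5-bis(methoxymethoxy)-4-(3-methylbut-2-en-1-yl)-2-(trimethylsilyl)phenyl trifluoromethanesulfonate | COCOc1cc(OS(=O)(=O)C(F)(F)F)c([Si](C)(C)C)c(OCOC)c1CC=C(C)C | intermediate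
12 | 4-hydroxyphenylacetic acid | OC(=O)Cc1ccc(O)cc1 | starting material
13 | methoxymethyl 2-[4-(methoxymethoxy)phenyl]acetate | COCOC(=O)Cc1ccc(OCOC)cc1 | intermediate (not isolated)
14 | 2-[4-(methoxymethoxy)phenyl]acetic acid | OC(=O)Cc1ccc(OCOC)cc1 | intermediate
15 | 3,5-bis(methoxymethoxy)-4-(3-methylbut-2-en-1-yl)benzyne (1,2-didehydrobenzene; triple bond between C1 and C2) | C1#CC=C(OCOC)C(CC=C(C)C)=C1OCOC | intermediate (not isolated)
16 | 1-[6-hydroxy-2,4-bis(methoxymethoxy)-3-(3-methylbut-2-en-1-yl)phenyl]-2-[4-(methoxymethoxy)phenyl]ethan-1-one | COCOc1ccc(CC(=O)c2c(O)cc(OCOC)c(CC=C(C)C)c2OCOC)cc1 | intermediate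
17 | N,N-dimethylformamide dimethyl acetal | COC(OC)N(C)C | starting material
18 | 3-(dimethylamino)-1-[6-hydroxy-2,4-bis(methoxymethoxy)-3-(3-methylbut-2-en-1-yl)phenyl]-2-[4-(methoxymethoxy)phenyl]prop-2-en-1-one (enamine geometry not fixed; either isomer cyclises) | CN(C)C=C(C(=O)c1c(O)cc(OCOC)c(CC=C(C)C)c1OCOC)c1ccc(OCOC)cc1 | intermediate (not isolated)
19 | 5,7-bis(methoxymethoxy)-3-[4-(methoxymethoxy)phenyl]-6-(3-methylbut-2-en-1-yl)-4H-chromen-4-one | COCOc1ccc(cc1)-c1coc2cc(OCOC)c(CC=C(C)C)c(OCOC)c2c1=O | intermediate
20 | 6-[(2E)-4-hydroxy-3-methylbut-2-en-1-yl]-5,7-bis(methoxymethoxy)-3-[4-(methoxymethoxy)phenyl]-4H-chromen-4-one | COCOc1ccc(cc1)-c1coc2cc(OCOC)c(C/C=C(\C)CO)c(OCOC)c2c1=O | intermediate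
21 | 5,7-dihydroxy-6-[(2E)-4-hydroxy-3-methylbut-2-en-1-yl]-3-(4-hydroxyphenyl)-4H-chromen-4-one | C/C(=C\Cc1c(O)cc2occ(-c3ccc(O)cc3)c(=O)c2c1O)CO | target

## Step count and least certain steps

Total step count: 11. Longest linear sequence: 10 steps (steps 1–6 and 8–11, from 1); step 7 is a one-step side branch.

**Step 8 (key step).** The most likely failure is protonation of the aryl anion before the acyl shift. The anion is stabilised by the neighbouring acetal oxygen and crowded on both sides, so O-arylation without insertion (the aryl ester) can compete. Lesser risks are further arylation of the product phenoxide and acetal loss at 125 °C.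
Fallback, from 8 and 14, returning at 16: the two are esterified (EDC·HCl, DMAP, CH2Cl2) to 2-bromo-3,5-bis(methoxymethoxy)-4-(3-methylbut-2-en-1-yl)phenyl 2-[4-(methoxymethoxy)phenyl]acetate F1. Treatment with n-BuLi (1.05 equiv) in THF at –100 °C should then trigger bromine–lithium exchange followed by the anionic Fries-type 1,3 O→C acyl shift. This generates the same ortho-ester aryl anion at low temperature with no proton source, with the regiochemistry fixed by the bromine, and gives 16 after work-up.

**Step 6.** The likely failures are quenching of the ortho-lithiated silyl ether before the silyl group has migrated (by moisture, or by premature hydrolysis of the labile silyl ether 9), and activation of the acetals by the anhydride if the phenolate is not consumed quickly.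
Fallback, from 7, returning at 11, avoiding both the halogen–metal exchange and the silyl migration: 7 is carbamoylated (Et2NCOCl, K2CO3, MeCN) to 3,5-bis(methoxymethoxy)-4-(3-methylbut-2-en-1-yl)phenyl N,N-diethylcarbamate F2. Carbamate-directed ortho-lithiation (s-BuLi, TMEDA, THF, –78 °C) with Me3SiCl quench gives 3,5-bis(methoxymethoxy)-4-(3-methylbut-2-en-1-yl)-2-(trimethylsilyl)phenyl N,N-diethylcarbamate F3. Reductive cleavage of the carbamate with Cp2Zr(H)Cl in THF gives 3,5-bis(methoxymethoxy)-4-(3-methylbut-2-en-1-yl)-2-(trimethylsilyl)phenol F4, and triflation with PhNTf2 and Cs2CO3 in MeCN returns 11.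

**Step 10.** The likely failures are over-oxidation of the new allylic alcohol to the enal and incomplete conversion, both inherent to this oxidation and costly this late in the route.
Fallback, from 19, returning at 20: cross-metathesis of the prenyl group with methacrolein (second-generation Hoveyda–Grubbs catalyst, CH2Cl2, 40 °C) should give (2E)-4-{5,7-bis(methoxymethoxy)-3-[4-(methoxymethoxy)phenyl]-4-oxo-4H-chromen-6-yl}-2-methylbut-2-enal F5, with the E geometry set by the conjugated enal. 1,2-Reduction of the aldehyde (NaBH4, CeCl3·7H2O, MeOH/THF, –40 °C) then gives 20.

**Step 11.** The likely failure is acid-promoted loss of the side chain's integrity once the flanking phenols are free: ionisation or solvolysis of the allylic alcohol, or ring closure of a phenol onto the chain.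
Fallback, from 19, returning at 21, so that acid never meets the allylic alcohol: 19 is deprotected first (aq. HCl/MeOH) to 5,7-dihydroxy-3-(4-hydroxyphenyl)-6-(3-methylbut-2-en-1-yl)-4H-chromen-4-one F6. Acetylation (Ac2O, pyridine) gives 6-(3-methylbut-2-en-1-yl)-4-oxo-3-[4-(acetyloxy)phenyl]-4H-chromene-5,7-diyl diacetate F7. The allylic oxidation of step 10 (SeO2, t-BuOOH, CH2Cl2) is then run on F7 to give 6-[(2E)-4-hydroxy-3-methylbut-2-en-1-yl]-4-oxo-3-[4-(acetyloxy)phenyl]-4H-chromene-5,7-diyl diacetate F8, and brief methanolysis (K2CO3, MeOH, 0 °C) gives 21.

## Further compounds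

F1 | step 8 | 2-bromo-3,5-bis(methoxymethoxy)-4-(3-methylbut-2-en-1-yl)phenyl 2-[4-(methoxymethoxy)phenyl]acetate | COCOc1ccc(CC(=O)Oc2cc(OCOC)c(CC=C(C)C)c(OCOC)c2Br)cc1
F2 | step 6 | 3,5-bis(methoxymethoxy)-4-(3-methylbut-2-en-1-yl)phenyl N,N-diethylcarbamate | CCN(CC)C(=O)Oc1cc(OCOC)c(CC=C(C)C)c(OCOC)c1
F3 | step 6 | 3,5-bis(methoxymethoxy)-4-(3-methylbut-2-en-1-yl)-2-(trimethylsilyl)phenyl N,N-diethylcarbamate | CCN(CC)C(=O)Oc1cc(OCOC)c(CC=C(C)C)c(OCOC)c1[Si](C)(C)C
F4 | step 6 | 3,5-bis(methoxymethoxy)-4-(3-methylbut-2-en-1-yl)-2-(trimethylsilyl)phenol | COCOc1cc(O)c([Si](C)(C)C)c(OCOC)c1CC=C(C)C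
F5 | step 10 | (2E)-4-{5,7-bis(methoxymethoxy)-3-[4-(methoxymethoxy)phenyl]-4-oxo-4H-chromen-6-yl}-2-methylbut-2-enal | COCOc1ccc(cc1)-c1coc2cc(OCOC)c(C/C=C(\C)C=O)c(OCOC)c2c1=O
F6 | step 11 | 5,7-dihydroxy-3-(4-hydroxyphenyl)-6-(3-methylbut-2-en-1-yl)-4H-chromen-4-one | CC(C)=CCc1c(O)cc2occ(-c3ccc(O)cc3)c(=O)c2c1O
F7 | step 11 | 6-(3-methylbut-2-en-1-yl)-4-oxo-3-[4-(acetyloxy)phenyl]-4H-chromene-5,7-diyl diacetate | CC(C)=CCc1c(OC(C)=O)cc2occ(-c3ccc(OC(C)=O)cc3)c(=O)c2c1OC(C)=O
F8 | step 11 | 6-[(2E)-4-hydroxy-3-methylbut-2-en-1-yl]-4-oxo-3-[4-(acetyloxy)phenyl]-4H-chromene-5,7-diyl diacetate | C/C(=C\Cc1c(OC(C)=O)cc2occ(-c3ccc(OC(C)=O)cc3)c(=O)c2c1OC(C)=O)CO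
A1 | alternative 1 | 5,7-bis(methoxymethoxy)-3-[4-(methoxymethoxy)phenyl]-4H-chromen-4-one | COCOc1ccc(cc1)-c1coc2cc(OCOC)cc(OCOC)c2c1=O
A2 | alternative 1 | 1-[2-(ethenyloxy)-4,6-bis(methoxymethoxy)phenyl]-2-[4-(methoxymethoxy)phenyl]prop-2-en-1-one | C=COc1cc(OCOC)cc(OCOC)c1C(=O)C(=C)c1ccc(OCOC)cc1
A3 | alternative 2 | racemic 6-[(2E)-4-{[tert-butyl(dimethyl)silyl]oxy}-3-methylbut-2-en-1-yl]-3-hydroxy-5,7-bis(methoxymethoxy)-3-[4-(methoxymethoxy)phenyl]-2,3-dihydro-4H-chromen-4-one | OC1(c2ccc(OCOC)cc2)COc2cc(OCOC)c(C/C=C(\C)CO[Si](C)(C)C(C)(C)C)c(OCOC)c2C1=O
A4 | alternative 2 | 5-[(2E)-4-{[tert-butyl(dimethyl)silyl]oxy}-3-methylbut-2-en-1-yl]-4,6-bis(methoxymethoxy)-2-{2-[4-(methoxymethoxy)phenyl]-2-oxoethoxy}benzaldehyde | O=Cc1c(OCC(=O)c2ccc(OCOC)cc2)cc(OCOC)c(C/C=C(\C)CO[Si](C)(C)C(C)(C)C)c1OCOC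
A5 | alternative 3 | 2-[4-(methoxymethoxy)phenyl]-1-(2,4,6-trihydroxyphenyl)ethan-1-one | COCOc1ccc(CC(=O)c2c(O)cc(O)cc2O)cc1
A6 | alternative 3 | methyl 8-[4-(methoxymethoxy)phenyl]-3,5,7-trioxooctanoate | COC(=O)CC(=O)CC(=O)CC(=O)Cc1ccc(OCOC)cc1
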